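**Retrosynthetic overview**
1. Last bond: the ester C–O, made by opening the spiro-epoxide of fragment B with the carboxylate of fragment A; both 4-methoxybenzyl groups come off at the end.
2. Fragment B: the seven-membered lactone comes from ozonolytic cleavage of ring A of a cis-fused bicyclic dienoate (one end becomes the methyl ester, the other the enal), then reduction and lactonisation.
3. That bicycle comes from a Diels–Alder reaction of (S)-4-isopropylcyclohex-2-enone with a 2-siloxydiene; the oxirane is added by a Corey–Chaykovsky reaction before ring A is cleaved.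
4. Fragment A: (R)-4-isopropylcyclohex-2-enone, conjugate vinyl addition with enol triflate trapping, ozonolysis, oxa-Michael/Horner–Wadsworth–Emmons olefination, Stille hydroxymethylation.
5. Ring order: cyclohexenone ring (aldol condensation), carbocyclic ring A (Diels–Alder), oxirane, ring A cleaved, oxepinone lactone.

Assumption: the prolinol ether catalysts, ethyl 2-(diethoxyphosphoryl)prop-2-enoate, (tributylstannyl)methanol and the triflating agents are bought, and the (2S) catalyst is taken to give the (S) aldehyde by the usual open-face enamine model (the (2R) catalyst the antipode). The route is designed on paper and has not been run.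

**Route**

Step 1
Reactants: 1 3-methylbutanal; 2 but-3-en-2-one
Product: 3 (2R)-5-oxo-2-(propan-2-yl)hexanal
Conditions: (2R)-2-[methoxy(diphenyl)methyl]pyrrolidine (5 mol%), ethyl 3,4-dihydroxybenzoate (20 mol%), neat, 4 °C
Reagents that add atoms: none
Why: Organocatalytic enamine Michael addition in which the prolinol ether blocks one face of the aldehyde enamine, so the enone adds to the open face and sets the (R) centre.

Step 2
Reactants: 3 (2R)-5-oxo-2-(propan-2-yl)hexanal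
Product: 4 (4R)-4-(propan-2-yl)cyclohex-2-en-1-one
Conditions: LiOH, iPrOH, 25 °C
Reagents that add atoms: none
Why: Intramolecular aldol condensation of the methyl ketone onto the aldehyde closes the cyclohexenone and leaves the existing stereocentre untouched.

Step 3
Reactants: 4 (4R)-4-(propan-2-yl)cyclohex-2-en-1-one
Product: 6 (3R,4R)-3-ethenyl-4-(propan-2-yl)cyclohex-1-en-1-yl trifluoromethanesulfonate, via magnesium enolate 5 (not isolated)
Conditions: CH2=CHMgBr, CuBr·SMe2 (10 mol%), THF, −78 °C; then 2-[N,N-bis(trifluoromethanesulfonyl)amino]-5-chloropyridine, −78 → 0 °C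
Reagents that add atoms: vinylmagnesium bromide C=C[Mg]Br; 2-[N,N-bis(trifluoromethanesulfonyl)amino]-5-chloropyridine O=S(=O)(N(c1ccc(Cl)cn1)S(=O)(=O)C(F)(F)F)C(F)(F)F
Why: Copper-catalysed conjugate addition puts the vinyl group anti to the isopropyl group (trans), and O-triflation of the enolate fixes the double bond regiospecifically.

Step 4
Reactants: 6 (3R,4R)-3-ethenyl-4-(propan-2-yl)cyclohex-1-en-1-yl trifluoromethanesulfonate
Product: 8 (3R,4R)-3-formyl-4-(propan-2-yl)cyclohex-1-en-1-yl trifluoromethanesulfonate, via ozonide 7 (not isolated)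
Conditions: O3, CH2Cl2, −78 °C; then Me2S, −78 → 20 °C
Reagents that add atoms: ozone [O-][O+]=O
Why: Ozonolysis cleaves only the electron-neutral vinyl group because the enol triflate alkene is strongly deactivated; the trans aldehyde is also the thermodynamic epimer.

Step 5
Reactants: 8 (3R,4R)-3-formyl-4-(propan-2-yl)cyclohex-1-en-1-yl trifluoromethanesulfonate; 9 ethyl 2-(diethoxyphosphoryl)prop-2-enoate; 10 (4-methoxyphenyl)methanol
Product: 12 ethyl (2E)-2-{[(4-methoxyphenyl)methoxy]methyl}-3-[(1S,6R)-6-(propan-2-yl)-3-(trifluoromethanesulfonyloxy)cyclohex-2-en-1-yl]prop-2-enoate (same spatial arrangement as 8; the descriptor changes by priority only), via phosphonate carbanion 11 (not isolated)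
Conditions: 10, NaH, THF, 0 °C; 9, 0 °C, 30 min; then 8, −78 → 0 °C
Reagents that add atoms: none
Why: Tandem oxa-Michael addition and Horner–Wadsworth–Emmons olefination, in which the α-substituted phosphonate carbanion and the α-branched aldehyde give the alkene with the ring trans to the ester (E).

Step 6
Reactants: 12 ethyl (2E)-2-{[(4-methoxyphenyl)methoxy]methyl}-3-[(1S,6R)-6-(propan-2-yl)-3-(trifluoromethanesulfonyloxy)cyclohex-2-en-1-yl]prop-2-enoate
Product: 13 ethyl (2E)-3-[(1R,6R)-3-(hydroxymethyl)-6-(propan-2-yl)cyclohex-2-en-1-yl]-2-{[(4-methoxyphenyl)methoxy]methyl}prop-2-enoate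
Conditions: Bu3SnCH2OH, Pd(PPh3)4 (5 mol%), LiCl (3 equiv), 1,4-dioxane, 90 °C
Reagents that add atoms: (tributylstannyl)methanol CCCC[Sn](CO)(CCCC)CCCC
Why: Migita–Kosugi–Stille coupling of the enol triflate with the hydroxymethylstannane installs the allylic CH2OH without touching the stereocentres.

Step 7
Reactants: 13 ethyl (2E)-3-[(1R,6R)-3-(hydroxymethyl)-6-(propan-2-yl)cyclohex-2-en-1-yl]-2-{[(4-methoxyphenyl)methoxy]methyl}prop-2-enoate
Product: 14 (2E)-3-[(1R,6R)-3-(hydroxymethyl)-6-(propan-2-yl)cyclohex-2-en-1-yl]-2-{[(4-methoxyphenyl)methoxy]methyl}prop-2-enoic acid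
Conditions: LiOH·H2O, THF/MeOH/H2O (3:1:1), 25 °C; work-up with 1 M HCl
Reagents that add atoms: lithium hydroxide [Li+].[OH-]
Why: Saponification of the only ester present, mild enough to leave the skipped diene and the benzylic ether alone.

Step 8
Reactants: 1 3-methylbutanal; 2 but-3-en-2-one
Product: 15 (2S)-5-oxo-2-(propan-2-yl)hexanal
Conditions: (2S)-2-[methoxy(diphenyl)methyl]pyrrolidine (5 mol%), ethyl 3,4-dihydroxybenzoate (20 mol%), neat, 4 °C
Reagents that add atoms: none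
Why: The same organocatalytic enamine Michael addition with the enantiomeric catalyst gives the (S) aldehyde.

Step 9
Reactants: 15 (2S)-5-oxo-2-(propan-2-yl)hexanal
Product: 16 (4S)-4-(propan-2-yl)cyclohex-2-en-1-one
Conditions: LiOH, iPrOH, 25 °C
Reagents that add atoms: none
Why: Intramolecular aldol condensation as in step 2.

Step 10
Reactants: 2 but-3-en-2-one
Product: 17 tert-butyl(buta-1,3-dien-2-yloxy)dimethylsilane
Conditions: tBuMe2SiOTf, Et3N, Et2O, 0 → 20 °C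
Reagents that add atoms: tert-butyldimethylsilyl trifluoromethanesulfonate CC(C)(C)[Si](C)(C)OS(=O)(=O)C(F)(F)F
Why: Soft enolisation and O-silylation of the enone gives the 2-siloxydiene.

Step 11
Reactants: 16 (4S)-4-(propan-2-yl)cyclohex-2-en-1-one; 17 tert-butyl(buta-1,3-dien-2-yloxy)dimethylsilane
Product: 18 (4S,4aS,8aS)-6-{[tert-butyl(dimethyl)silyl]oxy}-4-(propan-2-yl)-3,4,4a,5,8,8a-hexahydronaphthalen-1(2H)-one (cis-fused)
Conditions: AlBr3/AlMe3 (10:1, 0.3 equiv), toluene/CH2Cl2, −10 → 0 °C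
Reagents that add atoms: none
Why: Lewis-acid-promoted Diels–Alder reaction in which the diene adds to the enone face anti to the isopropyl group, giving the cis ring fusion, with the siloxy carbon para to the acyl-bearing carbon.

Step 12
Reactants: 18 (4S,4aS,8aS)-6-{[tert-butyl(dimethyl)silyl]oxy}-4-(propan-2-yl)-3,4,4a,5,8,8a-hexahydronaphthalen-1(2H)-one
Product: 20 (1R,4S,4aS,8aS)-6-{[tert-butyl(dimethyl)silyl]oxy}-4-(propan-2-yl)-3,4,4a,5,8,8a-hexahydro-2H-spiro[naphthalene-1,2'-oxirane] (oxirane O cis to C8, CH2 trans), via sulfonium betaine 19 (not isolated)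
Conditions: Me3S+ I−, KN(SiMe3)2, THF, −10 → 20 °C
Reagents that add atoms: trimethylsulfonium iodide C[S+](C)C.[I-]
Why: Corey–Chaykovsky epoxidation in which the small ylide attacks the ketone axially, anti to the axial C8a–C8 bond of the cis-fused bicycle, so the oxygen ends equatorial and cis to C8.

Step 13
Reactants: 20 (1R,4S,4aS,8aS)-6-{[tert-butyl(dimethyl)silyl]oxy}-4-(propan-2-yl)-3,4,4a,5,8,8a-hexahydro-2H-spiro[naphthalene-1,2'-oxirane]
Product: 21 (1R,4S,4aS,8aS)-4-(propan-2-yl)-3,4,4a,5-tetrahydro-2H-spiro[naphthalene-1,2'-oxiran]-6(8aH)-one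
Conditions: Pd(OAc)2 (10 mol%), O2 (1 atm), DMSO, 25 °C
Reagents that add atoms: none
Why: Saegusa–Ito oxidation of the regiodefined silyl enol ether gives the C7–C8 enone under neutral conditions that spare the oxirane.

Step 14
Reactants: 21 (1R,4S,4aS,8aS)-4-(propan-2-yl)-3,4,4a,5-tetrahydro-2H-spiro[naphthalene-1,2'-oxiran]-6(8aH)-one
Product: 23 (1R,4S,4aR,8aS)-4-(propan-2-yl)-3,4,4a,8a-tetrahydro-2H-spiro[naphthalene-1,2'-oxiran]-6-yl trifluoromethanesulfonate, via lithium dienolate 22 (not isolated)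
Conditions: LiN(iPr)2, THF, −78 °C; then PhNTf2, −78 → 0 °C
Reagents that add atoms: N-phenylbis(trifluoromethanesulfonimide) O=S(=O)(N(c1ccccc1)S(=O)(=O)C(F)(F)F)C(F)(F)F
Why: Kinetic α′-deprotonation of the enone gives the cross-conjugated dienolate, and its O-triflation places the new double bond at C5–C6 (enol triflate formation).

Step 15
Reactants: 23 (1R,4S,4aR,8aS)-4-(propan-2-yl)-3,4,4a,8a-tetrahydro-2H-spiro[naphthalene-1,2'-oxiran]-6-yl trifluoromethanesulfonate; 10 (4-methoxyphenyl)methanol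
Product: 24 (4-methoxyphenyl)methyl (1R,4S,4aR,8aS)-4-(propan-2-yl)-3,4,4a,8a-tetrahydro-2H-spiro[naphthalene-1,2'-oxirane]-6-carboxylate
Conditions: Pd(OAc)2 (5 mol%), PPh3 (10 mol%), CO (1 atm), Et3N, DMF, 50 °C
Reagents that add atoms: carbon monoxide [C-]#[O+]
Why: Palladium-catalysed alkoxycarbonylation of the dienyl triflate (oxidative addition, CO insertion, alcoholysis) introduces the carboxyl carbon as an acid-labile ester.

Step 16
Reactants: 24 (4-methoxyphenyl)methyl (1R,4S,4aR,8aS)-4-(propan-2-yl)-3,4,4a,8a-tetrahydro-2H-spiro[naphthalene-1,2'-oxirane]-6-carboxylate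
Product: 26 methyl (3R,4S,5R,6S)-5-[(1E)-2-formyl-3-[(4-methoxyphenyl)methoxy]-3-oxoprop-1-en-1-yl]-6-(propan-2-yl)-1-oxaspiro[2.5]octane-4-carboxylate, via methoxy hydroperoxide 25 (not isolated)
Conditions: O3 (1.0 equiv), NaHCO3, CH2Cl2/MeOH (4:1), −78 °C; then Ac2O, Et3N, CH2Cl2, 0 → 20 °C
Reagents that add atoms: ozone [O-][O+]=O; methanol CO
Why: Ozonolysis with Criegee fragmentation and Schreiber end-differentiation, in which ozone takes the more electron-rich C7–C8 alkene, the carbonyl oxide on the alkyl-substituted carbon is trapped by methanol and dehydrated to the methyl ester, and the other carbon becomes the enal whose cis relation to the ring is inherited from the ring alkene.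

Step 17
Reactants: 26 methyl (3R,4S,5R,6S)-5-[(1E)-2-formyl-3-[(4-methoxyphenyl)methoxy]-3-oxoprop-1-en-1-yl]-6-(propan-2-yl)-1-oxaspiro[2.5]octane-4-carboxylate
Product: 28 (4-methoxyphenyl)methyl (5aR,6S,9R,9aS)-1-oxo-6-(propan-2-yl)-1,3,5a,6,7,8-hexahydro-9aH-spiro[2-benzoxepine-9,2'-oxirane]-4-carboxylate, via hydroxy ester 27 (not isolated)
Conditions: NaBH4, CeCl3·7H2O, MeOH, −40 °C; then (ClBu2Sn)2O (5 mol%), toluene, 90 °C
Reagents that add atoms: none
Why: Luche 1,2-reduction of the enal, then tin-catalysed intramolecular transesterification, closes the seven-membered lactone because the hydroxymethyl group is cis to the ring carbon that carries the ester.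

Step 18
Reactants: 28 (4-methoxyphenyl)methyl (5aR,6S,9R,9aS)-1-oxo-6-(propan-2-yl)-1,3,5a,6,7,8-hexahydro-9aH-spiro[2-benzoxepine-9,2'-oxirane]-4-carboxylate; 14 (2E)-3-[(1R,6R)-3-(hydroxymethyl)-6-(propan-2-yl)cyclohex-2-en-1-yl]-2-{[(4-methoxyphenyl)methoxy]methyl}prop-2-enoic acid
Product: 29 [(5aR,6S,9R,9aS)-9-hydroxy-4-{[(4-methoxyphenyl)methoxy]carbonyl}-1-oxo-6-(propan-2-yl)-1,3,5a,6,7,8,9,9a-octahydro-2-benzoxepin-9-yl]methyl (2E)-3-[(1R,6R)-3-(hydroxymethyl)-6-(propan-2-yl)cyclohex-2-en-1-yl]-2-{[(4-methoxyphenyl)methoxy]methyl}prop-2-enoate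
Conditions: Cs2CO3 (0.3 equiv), DMF, 70 °C
Reagents that add atoms: none
Why: Base-catalysed epoxide ring opening by the carboxylate at the CH2 carbon (SN2) forms the ester link and reveals the tertiary alcohol with retention at the quaternary centre.

Step 19
Reactants: 29 the bis(4-methoxybenzyl)-protected ester from step 18
Product: 30 (5aR,6S,9R,9aS)-9-hydroxy-9-({[(2E)-2-(hydroxymethyl)-3-[(1R,6R)-3-(hydroxymethyl)-6-(propan-2-yl)cyclohex-2-en-1-yl]prop-2-enoyl]oxy}methyl)-1-oxo-6-(propan-2-yl)-1,3,5a,6,7,8,9,9a-octahydro-2-benzoxepine-4-carboxylic acid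
Conditions: CF3CO2H/CH2Cl2 (1:9), anisole (10 equiv), 0 °C
Reagents that add atoms: none
Why: Acidolysis ionises both 4-methoxybenzyl groups (ether and ester) to the benzylic cation, which anisole traps, in one operation.

**Compound list**
1 | 3-methylbutanal | CC(C)CC=O | starting material
2 | but-3-en-2-one | CC(=O)C=C | starting material
3 | (2R)-5-oxo-2-(propan-2-yl)hexanal | O=C[C@@H](C(C)C)CCC(C)=O | intermediate
4 | (4R)-4-(propan-2-yl)cyclohex-2-en-1-one | O=C1C=C[C@@H](C(C)C)CC1 | intermediate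
5 | bromomagnesium (3R,4R)-3-ethenyl-4-(propan-2-yl)cyclohex-1-en-1-olate | CC(C)[C@H]1CCC(O[Mg]Br)=C[C@@H]1C=C | intermediate
6 | (3R,4R)-3-ethenyl-4-(propan-2-yl)cyclohex-1-en-1-yl trifluoromethanesulfonate (vinyl trans to isopropyl) | CC(C)[C@H]1CCC(OS(=O)(=O)C(F)(F)F)=C[C@@H]1C=C | intermediate
7 | (3R,4R)-4-(propan-2-yl)-3-(1,2,4-trioxolan-3-yl)cyclohex-1-en-1-yl trifluoromethanesulfonate (trioxolane centre undefined) | CC(C)[C@H]1CCC(OS(=O)(=O)C(F)(F)F)=C[C@@H]1C1OCOO1 | intermediate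
8 | (3R,4R)-3-formyl-4-(propan-2-yl)cyclohex-1-en-1-yl trifluoromethanesulfonate | CC(C)[C@H]1CCC(OS(=O)(=O)C(F)(F)F)=C[C@@H]1C=O | intermediate
9 | ethyl 2-(diethoxyphosphoryl)prop-2-enoate | CCOC(=O)C(=C)P(=O)(OCC)OCC | starting material
10 | (4-methoxyphenyl)methanol | COc1ccc(CO)cc1 | starting material
11 | sodium 1-(diethoxyphosphoryl)-1-(ethoxycarbonyl)-2-[(4-methoxyphenyl)methoxy]ethan-1-ide | [Na+].CCOC(=O)[C-](COCc1ccc(OC)cc1)P(=O)(OCC)OCC | intermediate
12 | ethyl (2E)-2-{[(4-methoxyphenyl)methoxy]methyl}-3-[(1S,6R)-6-(propan-2-yl)-3-(trifluoromethanesulfonyloxy)cyclohex-2-en-1-yl]prop-2-enoate | CC(C)[C@H]1CCC(OS(=O)(=O)C(F)(F)F)=C[C@@H]1/C=C(\COCc1ccc(OC)cc1)C(=O)OCC | intermediate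
13 | ethyl (2E)-3-[(1R,6R)-3-(hydroxymethyl)-6-(propan-2-yl)cyclohex-2-en-1-yl]-2-{[(4-methoxyphenyl)methoxy]methyl}prop-2-enoate | CC(C)[C@H]1CCC(CO)=C[C@@H]1/C=C(\COCc1ccc(OC)cc1)C(=O)OCC | intermediate
14 | (2E)-3-[(1R,6R)-3-(hydroxymethyl)-6-(propan-2-yl)cyclohex-2-en-1-yl]-2-{[(4-methoxyphenyl)methoxy]methyl}prop-2-enoic acid | CC(C)[C@H]1CCC(CO)=C[C@@H]1/C=C(\COCc1ccc(OC)cc1)C(=O)O | intermediate
15 | (2S)-5-oxo-2-(propan-2-yl)hexanal | O=C[C@H](C(C)C)CCC(C)=O | intermediate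
16 | (4S)-4-(propan-2-yl)cyclohex-2-en-1-one | O=C1C=C[C@H](C(C)C)CC1 | intermediate
17 | tert-butyl(buta-1,3-dien-2-yloxy)dimethylsilane | C=CC(=C)O[Si](C)(C)C(C)(C)C | intermediate
18 | (4S,4aS,8aS)-6-{[tert-butyl(dimethyl)silyl]oxy}-4-(propan-2-yl)-3,4,4a,5,8,8a-hexahydronaphthalen-1(2H)-one (cis-fused, ring-fusion bonds trans to isopropyl) | O=C1CC[C@@H](C(C)C)[C@@H]2CC(O[Si](C)(C)C(C)(C)C)=CC[C@@H]21 | intermediate
19 | {[(1R,4S,4aS,8aS)-6-{[tert-butyl(dimethyl)silyl]oxy}-1-oxido-4-(propan-2-yl)-1,2,3,4,4a,5,8,8a-octahydronaphthalen-1-yl]methyl}dimethylsulfonium | [O-][C@]1(C[S+](C)C)CC[C@@H](C(C)C)[C@@H]2CC(O[Si](C)(C)C(C)(C)C)=CC[C@@H]21 | intermediate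
20 | (1R,4S,4aS,8aS)-6-{[tert-butyl(dimethyl)silyl]oxy}-4-(propan-2-yl)-3,4,4a,5,8,8a-hexahydro-2H-spiro[naphthalene-1,2'-oxirane] | C1O[C@@]12CC[C@@H](C(C)C)[C@@H]3CC(O[Si](C)(C)C(C)(C)C)=CC[C@@H]32 | intermediate
21 | (1R,4S,4aS,8aS)-4-(propan-2-yl)-3,4,4a,5-tetrahydro-2H-spiro[naphthalene-1,2'-oxiran]-6(8aH)-one | C1O[C@@]12CC[C@@H](C(C)C)[C@@H]3CC(=O)C=C[C@@H]32 | intermediate
22 | lithium (1R,4S,4aR,8aS)-4-(propan-2-yl)-3,4,4a,8a-tetrahydro-2H-spiro[naphthalene-1,2'-oxiran]-6-olate | C1O[C@@]12CC[C@@H](C(C)C)[C@@H]3C=C(O[Li])C=C[C@@H]32 | intermediate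
23 | (1R,4S,4aR,8aS)-4-(propan-2-yl)-3,4,4a,8a-tetrahydro-2H-spiro[naphthalene-1,2'-oxiran]-6-yl trifluoromethanesulfonate | C1O[C@@]12CC[C@@H](C(C)C)[C@@H]3C=C(OS(=O)(=O)C(F)(F)F)C=C[C@@H]32 | intermediate
24 | (4-methoxyphenyl)methyl (1R,4S,4aR,8aS)-4-(propan-2-yl)-3,4,4a,8a-tetrahydro-2H-spiro[naphthalene-1,2'-oxirane]-6-carboxylate | C1O[C@@]12CC[C@@H](C(C)C)[C@@H]3C=C(C(=O)OCc4ccc(OC)cc4)C=C[C@@H]32 | intermediate
25 | (4-methoxyphenyl)methyl (2E)-2-formyl-3-[(3R,4S,5R,6S)-4-[hydroperoxy(methoxy)methyl]-6-(propan-2-yl)-1-oxaspiro[2.5]octan-5-yl]prop-2-enoate (peroxyacetal centre undefined) | C1O[C@@]12CC[C@@H](C(C)C)[C@H](/C=C(\C=O)C(=O)OCc3ccc(OC)cc3)[C@@H]2C(OC)OO | intermediate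
26 | methyl (3R,4S,5R,6S)-5-[(1E)-2-formyl-3-[(4-methoxyphenyl)methoxy]-3-oxoprop-1-en-1-yl]-6-(propan-2-yl)-1-oxaspiro[2.5]octane-4-carboxylate | C1O[C@@]12CC[C@@H](C(C)C)[C@H](/C=C(\C=O)C(=O)OCc3ccc(OC)cc3)[C@@H]2C(=O)OC | intermediate
27 | methyl (3R,4S,5R,6S)-5-[(1E)-2-(hydroxymethyl)-3-[(4-methoxyphenyl)methoxy]-3-oxoprop-1-en-1-yl]-6-(propan-2-yl)-1-oxaspiro[2.5]octane-4-carboxylate | C1O[C@@]12CC[C@@H](C(C)C)[C@H](/C=C(\CO)C(=O)OCc3ccc(OC)cc3)[C@@H]2C(=O)OC | intermediate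
28 | (4-methoxyphenyl)methyl (5aR,6S,9R,9aS)-1-oxo-6-(propan-2-yl)-1,3,5a,6,7,8-hexahydro-9aH-spiro[2-benzoxepine-9,2'-oxirane]-4-carboxylate (cis-fused lactone) | C1O[C@@]12CC[C@@H](C(C)C)[C@@H]3C=C(C(=O)OCc4ccc(OC)cc4)COC(=O)[C@@H]32 | intermediate
29 | [(5aR,6S,9R,9aS)-9-hydroxy-4-{[(4-methoxyphenyl)methoxy]carbonyl}-1-oxo-6-(propan-2-yl)-1,3,5a,6,7,8,9,9a-octahydro-2-benzoxepin-9-yl]methyl (2E)-3-[(1R,6R)-3-(hydroxymethyl)-6-(propan-2-yl)cyclohex-2-en-1-yl]-2-{[(4-methoxyphenyl)methoxy]methyl}prop-2-enoate | CC(C)[C@H]1CCC(CO)=C[C@@H]1/C=C(\COCc1ccc(OC)cc1)C(=O)OC[C@@]1(O)CC[C@@H](C(C)C)[C@@H]2C=C(C(=O)OCc3ccc(OC)cc3)COC(=O)[C@@H]21 | intermediate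
30 | (5aR,6S,9R,9aS)-9-hydroxy-9-({[(2E)-2-(hydroxymethyl)-3-[(1R,6R)-3-(hydroxymethyl)-6-(propan-2-yl)cyclohex-2-en-1-yl]prop-2-enoyl]oxy}methyl)-1-oxo-6-(propan-2-yl)-1,3,5a,6,7,8,9,9a-octahydro-2-benzoxepine-4-carboxylic acid | CC(C)[C@H]1CCC(CO)=C[C@@H]1/C=C(\CO)C(=O)OC[C@@]1(O)CC[C@@H](C(C)C)[C@@H]2C=C(C(=O)O)COC(=O)[C@@H]21 | target

**Totals and weak points**

Total step count: 19. Longest linear sequence: 11 steps (steps 8, 9 and 11 to 19).

The step most likely to fail is step 12: the basic ylide may epimerise the cis-fused ketone or react sluggishly at the hindered carbonyl. The fallback sets out from 18 and comes back at 20. The less basic reagent (iPrO)Me2SiCH2MgCl with CeCl3 in THF at −78 °C adds from the same axial direction and gives the β-hydroxysilane F1. A fluoride-free Tamao oxidation (H2O2, KHCO3, THF/MeOH), chosen so that the silyl enol ether survives, gives the 1,2-diol F2. Tosylation of the primary hydroxyl (TsCl, Et3N) gives the monotosylate F3, and NaH in THF closes the oxirane to 20.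

The second is step 16: ozone may not discriminate well enough between the two alkenes of the dienoate, and the 2-formyl acrylate in 26 can isomerise about its double bond. The fallback sets out from 23 and comes back at 28, moving the carbonylation to the end. The same ozonolysis protocol on the triflate 23, whose enol triflate alkene is far more deactivated, gives the ester aldehyde F4. Luche reduction and tin-catalysed ring closure as in step 17 give the lactone triflate F5. Alkoxycarbonylation as in step 15 (Pd(OAc)2, PPh3, CO, 10, Et3N) then gives 28.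

The third is step 18: the epoxide CH2 is hindered, and the carboxylate can instead attack the allylic C–O bond of the lactone. The fallback sets out from 27, taken from step 17 before the tin-catalysed ring closure, and comes back at 29, so the union is done while no allylic ester is present. 27 and 14 with Cs2CO3 in DMF at 70 °C give the seco ester F6, and (ClBu2Sn)2O in toluene at 90 °C then closes the lactone to 29.

Further compounds
F1 | step 12 | (1R,4S,4aS,8aS)-6-{[tert-butyl(dimethyl)silyl]oxy}-1-{[dimethyl(propan-2-yloxy)silyl]methyl}-4-(propan-2-yl)-1,2,3,4,4a,5,8,8a-octahydronaphthalen-1-ol | CC(C)O[Si](C)(C)C[C@@]1(O)CC[C@@H](C(C)C)[C@@H]2CC(O[Si](C)(C)C(C)(C)C)=CC[C@@H]21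
F2 | step 12 | (1R,4S,4aS,8aS)-6-{[tert-butyl(dimethyl)silyl]oxy}-1-(hydroxymethyl)-4-(propan-2-yl)-1,2,3,4,4a,5,8,8a-octahydronaphthalen-1-ol | OC[C@@]1(O)CC[C@@H](C(C)C)[C@@H]2CC(O[Si](C)(C)C(C)(C)C)=CC[C@@H]21
F3 | step 12 | [(1R,4S,4aS,8aS)-6-{[tert-butyl(dimethyl)silyl]oxy}-1-hydroxy-4-(propan-2-yl)-1,2,3,4,4a,5,8,8a-octahydronaphthalen-1-yl]methyl 4-methylbenzenesulfonate | Cc1ccc(cc1)S(=O)(=O)OC[C@@]1(O)CC[C@@H](C(C)C)[C@@H]2CC(O[Si](C)(C)C(C)(C)C)=CC[C@@H]21
F4 | step 16 | methyl (3R,4S,5R,6S)-5-[(1E)-3-oxo-2-(trifluoromethanesulfonyloxy)prop-1-en-1-yl]-6-(propan-2-yl)-1-oxaspiro[2.5]octane-4-carboxylate | C1O[C@@]12CC[C@@H](C(C)C)[C@H](/C=C(\C=O)OS(=O)(=O)C(F)(F)F)[C@@H]2C(=O)OC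
F5 | step 16 | (5aR,6S,9R,9aS)-1-oxo-6-(propan-2-yl)-1,3,5a,6,7,8-hexahydro-9aH-spiro[2-benzoxepine-9,2'-oxiran]-4-yl trifluoromethanesulfonate | C1O[C@@]12CC[C@@H](C(C)C)[C@@H]3C=C(OS(=O)(=O)C(F)(F)F)COC(=O)[C@@H]32
F6 | step 18 | methyl (1S,2R,5S,6R)-2-hydroxy-6-[(1E)-2-(hydroxymethyl)-3-[(4-methoxyphenyl)methoxy]-3-oxoprop-1-en-1-yl]-2-({[(2E)-3-[(1R,6R)-3-(hydroxymethyl)-6-(propan-2-yl)cyclohex-2-en-1-yl]-2-{[(4-methoxyphenyl)methoxy]methyl}prop-2-enoyl]oxy}methyl)-5-(propan-2-yl)cyclohexane-1-carboxylate | CC(C)[C@H]1CCC(CO)=C[C@@H]1/C=C(\COCc1ccc(OC)cc1)C(=O)OC[C@@]1(O)CC[C@@H](C(C)C)[C@H](/C=C(\CO)C(=O)OCc2ccc(OC)cc2)[C@@H]1C(=O)OC
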